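**Retrosynthetic overview**
- The five-membered ring is closed last: a (guaiazulenylmethyl)phosphonate carbanion is C-acylated by a masked o-acetylbenzoate (a 3-methoxyphthalide pseudo-ester), then an intramolecular Horner–Wadsworth–Emmons reaction forms C2=C3.
- The tetrasubstituted benzene ring is made first, in one operation, by dearomatizing Diels–Alder/cycloaromatization of 5-methylfurfural N,N-dimethylhydrazone with (E)-4-oxopent-2-enoic acid; this key step is an untested extension of the known furfural-hydrazone cycloaromatization, and the regiochemistry is predicted, not precedented.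
- The azulene is bought intact as guaiazulene and converted into the phosphonate by Mannich reaction, N-methylation and Michaelis–Arbuzov reaction.
- The aldehyde travels as the dimethylhydrazone (which also activates and orients the furan) and is unveiled last.
- Ring order: benzene ring (from the furan), then the indenone five-membered ring; the azulene rings are never built.

Assumption: the SMILES has no stereodescriptor and the molecule has no stereocentre (the azulenyl–indenone axis is taken as freely rotating), so the target is made as the single achiral compound drawn.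

**Step 1**
Reactants: 1 5-methylfurfural; 2 N,N-dimethylhydrazine; 3 (E)-4-oxopent-2-enoic acid
Product: 6 rac-4-[(E)-(2,2-dimethylhydrazinylidene)methyl]-3-hydroxy-3,7-dimethyl-2-benzofuran-1(3H)-one, via furfural hydrazone 4 (not isolated), via oxanorbornene cycloadduct 5 (not isolated)
Conditions: 1 (1.05 equiv), 2 (1.0 equiv), 4 Å MS, ClCH2CH2Cl, 23 °C, 2 h; then 3 (1.1 equiv), 70 °C, 24 h
Reagents that add atoms: none
Why: Condensation gives the electron-rich aza-enamine furan 4, which undergoes a dearomatizing Diels–Alder reaction with the keto acid in which the furan terminus remote from the hydrazone donor (the methyl-bearing carbon) bonds to the alkene carbon β to the stronger ketone acceptor, so that acetyl ends up next to the CH=N carbon and CO2H next to the ring methyl, after which oxanorbornene 5 opens with hydrazone assistance and loses water (cycloaromatization, catalysed by the substrate's own CO2H) to give the o-acetylbenzoic acid that rests as lactol 6; the stereocentres of 5 are erased and the lactol carbon of 6 is racemic and disappears in step 5.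

**Step 2**
Reactants: 6 rac-4-[(E)-(2,2-dimethylhydrazinylidene)methyl]-3-hydroxy-3,7-dimethyl-2-benzofuran-1(3H)-one
Product: 7 rac-4-[(E)-(2,2-dimethylhydrazinylidene)methyl]-3-methoxy-3,7-dimethyl-2-benzofuran-1(3H)-one
Conditions: MeOH, pyridinium p-toluenesulfonate (0.2 equiv), 3 Å MS, 60 °C
Reagents that add atoms: methanol, CO
Why: Pseudo-ester formation by acid-catalysed acetal exchange, in which the tertiary benzylic lactol ionizes to a cyclic oxocarbenium ion that methanol traps, while normal Fischer esterification of the 2,6-disubstituted benzoic acid is sterically blocked and the hydrazone is inert to this weak acid; the new centre is racemic and is removed in step 5.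

**Step 3**
Reactants: 8 guaiazulene (7-isopropyl-1,4-dimethylazulene); 9 N,N-dimethylmethylideneammonium iodide
Product: 10 1-(5-isopropyl-3,8-dimethylazulen-1-yl)-N,N-dimethylmethanamine
Conditions: CH2Cl2, 23 °C, 2 h; then aq. NaOH
Reagents that add atoms: none
Why: Mannich-type electrophilic aromatic substitution in which the iminium ion attacks C3 of guaiazulene, the only free and by far the most nucleophilic position of the five-membered ring.

**Step 4**
Reactants: 10 1-(5-isopropyl-3,8-dimethylazulen-1-yl)-N,N-dimethylmethanamine; 11 iodomethane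
Product: 13 diethyl [(5-isopropyl-3,8-dimethylazulen-1-yl)methyl]phosphonate, via azulenylmethyl trimethylammonium iodide 12 (not isolated)
Conditions: 11 (1.1 equiv), MeCN, 0 → 23 °C; then P(OEt)3 (3 equiv), 80 °C
Reagents that add atoms: triethyl phosphite, CCOP(OCC)OCC
Why: N-Methylation turns the amine into a trimethylamine leaving group, ionization gives the strongly stabilized azulenylmethyl cation, and triethyl phosphite captures it and is dealkylated by iodide (gramine-type Michaelis–Arbuzov reaction).

**Step 5**
Reactants: 13 diethyl [(5-isopropyl-3,8-dimethylazulen-1-yl)methyl]phosphonate; 7 rac-4-[(E)-(2,2-dimethylhydrazinylidene)methyl]-3-methoxy-3,7-dimethyl-2-benzofuran-1(3H)-one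
Product: 15 4-[(E)-(2,2-dimethylhydrazinylidene)methyl]-2-(5-isopropyl-3,8-dimethylazulen-1-yl)-3,7-dimethyl-1H-inden-1-one, via keto phosphonate 14 (not isolated)
Conditions: 13 (1.15 equiv), LiN(iPr)2 (1.15 equiv), THF, −78 °C, 30 min; add 7 (1.0 equiv); −78 → 23 °C; then 60 °C
Reagents that add atoms: none
Why: Kinetic α-phosphonyl lithiation and C-acylation at the lactone carbonyl of the pseudo-ester (ring opening and loss of methoxide unmask the o-acetyl group only after the acylation) are followed by intramolecular Horner–Wadsworth–Emmons olefination of the phosphonoenolate onto the neighbouring methyl ketone, which closes the five-membered ring as the tetrasubstituted indenone double bond (the classical enol-lactone-to-enone phosphonate annulation, with LiOMe released in situ as the base); no stereocentre remains.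

**Step 6**
Reactants: 15 4-[(E)-(2,2-dimethylhydrazinylidene)methyl]-2-(5-isopropyl-3,8-dimethylazulen-1-yl)-3,7-dimethyl-1H-inden-1-one
Product: 16 2-(5-isopropyl-3,8-dimethylazulen-1-yl)-3,7-dimethyl-1-oxo-1H-indene-4-carbaldehyde
Conditions: OHC–CO2H·H2O (5 equiv), THF/H2O 4:1, 40 °C
Reagents that add atoms: water, O
Why: Hydrazone hydrolysis driven by transhydrazonation, in which water cleaves the protonated hydrazone and glyoxylic acid irreversibly traps the N,N-dimethylhydrazine, under oxidant-free and only weakly acidic conditions that the azulene and the indenone tolerate; no stereocentre is formed.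

**Compound list**
1 | 5-methylfurfural | Cc1ccc(C=O)o1 | starting material
2 | N,N-dimethylhydrazine | CN(C)N | starting material
3 | (E)-4-oxopent-2-enoic acid | CC(=O)/C=C/C(=O)O | starting material
4 | (E)-1,1-dimethyl-2-[(5-methylfuran-2-yl)methylidene]hydrazine | Cc1ccc(/C=N/N(C)C)o1 | intermediate
5 | 2-acetyl-1-[(E)-(2,2-dimethylhydrazinylidene)methyl]-4-methyl-7-oxabicyclo[2.2.1]hept-5-ene-3-carboxylic acid (racemic; 2,3-trans; endo/exo mixture, ring stereocentres left undefined because all are erased on aromatization) | CC(=O)C1C(C(=O)O)C2(C)C=CC1(/C=N/N(C)C)O2 | intermediate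
6 | rac-4-[(E)-(2,2-dimethylhydrazinylidene)methyl]-3-hydroxy-3,7-dimethyl-2-benzofuran-1(3H)-one (lactol form of 2-acetyl-3-[(E)-(2,2-dimethylhydrazinylidene)methyl]-6-methylbenzoic acid) | CC1(O)OC(=O)c2c(C)ccc(/C=N/N(C)C)c21 | intermediate
7 | rac-4-[(E)-(2,2-dimethylhydrazinylidene)methyl]-3-methoxy-3,7-dimethyl-2-benzofuran-1(3H)-one | COC1(C)OC(=O)c2c(C)ccc(/C=N/N(C)C)c21 | intermediate
8 | guaiazulene (7-isopropyl-1,4-dimethylazulene) | c1cc(C)c2cc(C(C)C)ccc(C)c1-2 | starting material
9 | N,N-dimethylmethylideneammonium iodide | C=[N+](C)C.[I-] | starting material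
10 | 1-(5-isopropyl-3,8-dimethylazulen-1-yl)-N,N-dimethylmethanamine | CN(C)Cc1cc(C)c2cc(C(C)C)ccc(C)c1-2 | intermediate
11 | iodomethane | CI | starting material
12 | [(5-isopropyl-3,8-dimethylazulen-1-yl)methyl]trimethylammonium iodide | C[N+](C)(C)Cc1cc(C)c2cc(C(C)C)ccc(C)c1-2.[I-] | intermediate
13 | diethyl [(5-isopropyl-3,8-dimethylazulen-1-yl)methyl]phosphonate | CCOP(=O)(OCC)Cc1cc(C)c2cc(C(C)C)ccc(C)c1-2 | intermediate
14 | rac-diethyl {2-[2-acetyl-3-[(E)-(2,2-dimethylhydrazinylidene)methyl]-6-methylphenyl]-1-(5-isopropyl-3,8-dimethylazulen-1-yl)-2-oxoethyl}phosphonate (present as its lithium enolate) | CCOP(=O)(OCC)C(c1cc(C)c2cc(C(C)C)ccc(C)c1-2)C(=O)c1c(C)ccc(/C=N/N(C)C)c1C(C)=O | intermediate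
15 | 4-[(E)-(2,2-dimethylhydrazinylidene)methyl]-2-(5-isopropyl-3,8-dimethylazulen-1-yl)-3,7-dimethyl-1H-inden-1-one | CC1=C(c2cc(C)c3cc(C(C)C)ccc(C)c2-3)C(=O)c2c(C)ccc(/C=N/N(C)C)c21 | intermediate
16 | 2-(5-isopropyl-3,8-dimethylazulen-1-yl)-3,7-dimethyl-1-oxo-1H-indene-4-carbaldehyde | CC1=C(c2cc(C)c3cc(C(C)C)ccc(C)c2-3)C(=O)c2c(C)ccc(C=O)c21 | target

**Step count**
Total: 6 steps. Longest linear sequence: 4 steps (1 → 6 → 7 → 15 → 16; the guaiazulene branch 8 → 10 → 13 → 15 → 16 is also 4).

**Three steps most likely to fail, each with a fallback**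

Step 1 (key cycloaromatization). The risks are incomplete regiocontrol (ketone against acid as the directing acceptor, with a methyl on the reacting furan terminus), partial loss of the hydrazone to the free carboxylic acid, and sluggish cycloaddition. The fallback sets out from 4 and comes back at 6. Hydrazone 4 is isolated by evaporation and heated in toluene at 110 °C with the neutral dienophile ethyl (E)-4-oxopent-2-enoate, then with a little AcOH to complete the dehydration. This gives ethyl 2-acetyl-3-[(E)-(2,2-dimethylhydrazinylidene)methyl]-6-methylbenzoate F1, from which the regioisomer is removed by chromatography at this neutral ester stage. Saponification with LiOH in THF/H2O, assisted by the neighbouring ketone through its cyclic hemiketal, and acidification to pH 4 return lactol 6.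

Step 5 (acylation/olefination). The 4-methyl group of the guaiazulene unit is itself acidic and may compete with the α-phosphonyl position, and the lactone carbonyl is flanked by an ortho methyl. Alkyllithium bases are excluded because they add to the seven-membered ring. The fallback sets out from 12 and comes back at 15, and replaces the phosphonate carbanion by a far more acidic phosphonium ylide. Ammonium iodide 12 is heated with PPh3 in MeCN to give [(5-isopropyl-3,8-dimethylazulen-1-yl)methyl]triphenylphosphonium iodide F2. Deprotonation with NaN(SiMe3)2 in THF at 0 °C (too weak a base to touch the azulene methyl) and addition of 7 give the acyl ylide 1-{2-acetyl-3-[(E)-(2,2-dimethylhydrazinylidene)methyl]-6-methylphenyl}-2-(5-isopropyl-3,8-dimethylazulen-1-yl)-2-(triphenylphosphoranylidene)ethan-1-one F3. Heating F3 in toluene at 110 °C closes the ring by intramolecular Wittig reaction to give 15.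

Step 6 (unveiling the aldehyde). The hydrazone on the electron-poor indenone may hydrolyse slowly, and the azulene forbids the usual oxidative cleavages. The fallback sets out from 7 and comes back at 16, and changes the protecting group before the azulene is introduced. Pseudo-ester 7 is treated with HCl in MeOH/HC(OMe)3 at 23 °C to give 4-(dimethoxymethyl)-3-methoxy-3,7-dimethyl-2-benzofuran-1(3H)-one F4. F4 is coupled with lithiated 13 exactly as in step 5 to give 4-(dimethoxymethyl)-2-(5-isopropyl-3,8-dimethylazulen-1-yl)-3,7-dimethyl-1H-inden-1-one F5. The dimethyl acetal of F5 is cleaved with pyridinium p-toluenesulfonate in wet acetone at 23 °C to give 16.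

**Further compounds**
F1 | step 1 | ethyl 2-acetyl-3-[(E)-(2,2-dimethylhydrazinylidene)methyl]-6-methylbenzoate | CCOC(=O)c1c(C)ccc(/C=N/N(C)C)c1C(C)=O
F2 | step 5 | [(5-isopropyl-3,8-dimethylazulen-1-yl)methyl]triphenylphosphonium iodide | c1ccccc1[P+](c1ccccc1)(c1ccccc1)Cc1cc(C)c2cc(C(C)C)ccc(C)c1-2.[I-]
F3 | step 5 | 1-{2-acetyl-3-[(E)-(2,2-dimethylhydrazinylidene)methyl]-6-methylphenyl}-2-(5-isopropyl-3,8-dimethylazulen-1-yl)-2-(triphenylphosphoranylidene)ethan-1-one | CC(=O)c1c(/C=N/N(C)C)ccc(C)c1C(=O)C(=P(c1ccccc1)(c1ccccc1)c1ccccc1)c1cc(C)c2cc(C(C)C)ccc(C)c1-2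
F4 | step 6 | rac-4-(dimethoxymethyl)-3-methoxy-3,7-dimethyl-2-benzofuran-1(3H)-one | COC(OC)c1ccc(C)c2c1C(C)(OC)OC2=O
F5 | step 6 | 4-(dimethoxymethyl)-2-(5-isopropyl-3,8-dimethylazulen-1-yl)-3,7-dimethyl-1H-inden-1-one | CC1=C(c2cc(C)c3cc(C(C)C)ccc(C)c2-3)C(=O)c2c(C)ccc(C(OC)OC)c21
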